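The data come from a simulation for an exercise, and the scatter is random.

How far has the starting material gone at 40 min, and how much of the unused reagent is still free?

common to all: starting material 0.20 M; initiator 1.2 mol%

|  | reagent | remark | time |
|---|---|---|---|
| summer | 3 equiv | the very flask that is asked about, followed so far |  |
| autumn | 4.5 equiv | run made earlier |  |
| flask | 3.00 equiv |  | 40 min |

| run | time / min | starting material / % | product / % |
|---|---|---|---|
| summer | 0.667 | 97 | 5 |
| summer | 2.00 | 76 | 22 |
| summer | 4.00 | 57 | 51 |
| summer | 6.00 | 34 | 65 |
| summer | 8.00 | 26 | 70 |
| autumn | 1.33 | 85 | 19 |
| autumn | 4.00 | 52 | 50 |
| autumn | 8.00 | 29 | 78 |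
| autumn | 12.0 | 11 | 86 |
| autumn | 15.0 | 7 | 90 |

(each reading ± 2 percentage points)

- amounts and yields of by-product count idle adduct and crystals too
- given per volume of solution although it is solid: crystals
- steps that have been proposed: initiator -> 2 initiating radical; starting material + initiating radical -> capped initiator + first chain carrier; reagent + first chain carrier -> product + second chain carrier; starting material + second chain carrier -> by-product + first chain carrier; 2 second chain carrier -> ended chains; reagent + by-product <-> idle adduct; crystals <-> by-product
- the earlier runs do not show how much of reagent is bound; that part of a forecast is a guess

1. part of the starting material that has reacted at 40 min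
2. share of the unused reagent that is free and not bound as idle adduct, at 40 min

1. We follow one molecule of starting material and ask its chance of reacting in each minute, and we call this the loss constant, which is ln(charged over left) divided by the time, the pseudo-first-order constant of these runs.

2. The last summer reading gives 0.168 /min with 3 equiv of reagent, and the last autumn reading, a separate run with 4.5 equiv, gives 0.177 /min, so the two ways agree and we trust their mean, 0.173 /min.

3. Held to 40 min in the asked flask, this constant leaves 0.0994% of the starting material, so our reckoning is 99.9% reacted, provided the reagent lasts; the proposed steps spend one equivalent of reagent per product, and 3.00 equiv are charged.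

4. The runs do not show how much reagent is bound, so we offer no number for fr.

5. The forecast gives 99% for c and 75% for fr, and says of the second figure, “Binding strength and crystallisation are unknown”.

6. The flask gives 99.9% reacted and 99.4% of the unused reagent free. At 40.0 min the crystals in this flask amount to 97.6% of the starting material charged, and the idle adduct to 1.13%. Held to 20.0 min, the loss constant leaves 3.14% of the starting material, and this flask then holds 3.55%.

    initiator → 2 initiating radical (k = 1.16 × 10⁻⁴ /min)
    starting material + initiating radical → capped initiator + first chain carrier (k = 1.84 × 10⁵ /M/s)
    reagent + first chain carrier → product + second chain carrier (k = 2.58 × 10⁵ /M/min)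
    starting material + second chain carrier → by-product + first chain carrier (k = 41200 /M/s)
    2 second chain carrier → ended chains (k = 1.00 × 10⁶ /M/s)
    reagent + by-product ⇌ idle adduct, settled at all times (K = 2.52 /M)
    crystals ⇌ by-product, rate k7*(cs7 - [by-product]) while solid is left; crystals form when [by-product] > cs7 (solubility = 2.20 mM, k = 1.09 /min)

7. With 0.750 equiv of reagent, one equivalent per product allows that share of the charge to react, and the loss constant reaches it after about 8.01 min, so we expect this second flask to stop there. At 40.0 min it shows 75.0% reacted, with 0% of the reagent left and 25.0% of the starting material: here the reagent is the limiting reagent.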